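**Strategy.** Ring A is cut into three alkynes. Because its four substituents (C3a carbon, C7a oxygen, C7 oxygen, C5 side chain) keep the C2/C3 stereo-pair and the C1'/C2' stereo-pair apart, each pair is built separately and ring A is formed last. One ruthenium-catalysed (2+2+2) cycloaddition unites a 1,6-diyne, whose O1–C2–C3 tether joins a C-triethylsilyl ynol ether to a terminal alkyne, with the lactate-derived alkyne: it makes C3a–C7a, C4–C5 and C6–C7 and closes the benzene and dihydrofuran rings together. Silicon marks C7 for later exchange to methoxy. The tethered alkyne stays capped with SiMe3 until the ynol ether is in place, since its C–H would not survive butyllithium.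

Key step: step 11

Remark: O-benzylvanillin and (R)-4-(trimethylsilyl)but-3-yn-2-ol are taken as purchasable. The (R)-mesylate is assigned to the (2S) methyl centre by reasoning (anti SN2′ palladation, retentive transfer to zinc, closed SE2′ transition state), not by a checked literature case.

Step 1
Reactants: 1 (R)-4-(trimethylsilyl)but-3-yn-2-ol
Product: 2 (R)-4-(trimethylsilyl)but-3-yn-2-yl methanesulfonate
Conditions: MsCl, Et3N, CH2Cl2, −78 → 0 °C
Reagents that add atoms: methanesulfonyl chloride, CS(=O)(=O)Cl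
Why: O-sulfonylation (mesylation) of a secondary alcohol touches only the O–H bond, so the (R) centre is retained.

Step 2
Reactants: 2 (R)-4-(trimethylsilyl)but-3-yn-2-yl methanesulfonate; 3 4-(benzyloxy)-3-methoxybenzaldehyde
Product: 5 (1S,2S)-1-[4-(benzyloxy)-3-methoxyphenyl]-2-methyl-4-(trimethylsilyl)but-3-yn-1-ol, via allenylzinc 4 (not isolated)
Conditions: Pd(OAc)2 (5 mol %), PPh3 (5 mol %), Et2Zn (3 equiv), THF, −78 → −20 °C
Reagents that add atoms: none
Why: Marshall propargylation, in which zerovalent palladium displaces the mesylate in anti SN2′ fashion, zinc takes over the allenyl group with retention, and the (aS)-allenylzinc adds through a closed six-membered SE2′ transition state, so that chirality transfer should fix C2 as S and the aryl group lying away from the allenyl methyl should give the anti (1S) alcohol.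

Step 3
Reactants: 5 (1S,2S)-1-[4-(benzyloxy)-3-methoxyphenyl]-2-methyl-4-(trimethylsilyl)but-3-yn-1-ol; 6 trichloroethylene
Product: 8 (E)-1,2-dichlorovinyl ether of alcohol 5, via dichloroethyne 7 (not isolated)
Conditions: KH (2.2 equiv), THF, 0 °C; Cl2C=CHCl (1.2 equiv), −50 °C → rt
Reagents that add atoms: none
Why: Anti addition of the alkoxide to dichloroethyne generated in the flask from trichloroethylene (the standard addition route to alkynyl ether precursors) should give the (E)-dichlorovinyl ether with both stereocentres untouched, the alkyne C–H being masked by SiMe3.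

Step 4
Reactants: 8 (E)-1,2-dichlorovinyl ether of alcohol 5
Product: 11 (1S,2S)-1-[4-(benzyloxy)-3-methoxyphenyl]-2-methyl-4-(trimethylsilyl)but-3-yn-1-yl (triethylsilyl)ethynyl ether, via chloroethynyl ether 9 (not isolated), via lithium alkoxyacetylide 10 (not isolated)
Conditions: n-BuLi (2.3 equiv), THF, −78 °C; Et3SiCl, −78 → 0 °C
Reagents that add atoms: chlorotriethylsilane, CC[Si](Cl)(CC)CC
Why: Dehydrochlorination followed by lithium–chlorine exchange gives the lithium alkoxyacetylide, which is silylated at carbon; because the other alkyne carries SiMe3 there is no second acetylide to compete, and −78 °C should keep the benzylic ether from Wittig rearrangement.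

Step 5
Reactants: 11 (1S,2S)-1-[4-(benzyloxy)-3-methoxyphenyl]-2-methyl-4-(trimethylsilyl)but-3-yn-1-yl (triethylsilyl)ethynyl ether
Product: 12 (1S,2S)-1-[4-(benzyloxy)-3-methoxyphenyl]-2-methylbut-3-yn-1-yl (triethylsilyl)ethynyl ether
Conditions: K2CO3 (0.3 equiv), MeOH–THF (1:2), 0 °C, short contact
Reagents that add atoms: none
Why: Base-catalysed methanolysis of alkynylsilanes proceeds by attack at silicon and is far faster for SiMe3 than for SiEt3, so brief treatment at 0 °C should unmask the terminal alkyne while the ynol ether keeps its silyl group and the basic medium disfavours solvolysis at the benzylic carbon.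

Step 6
Reactants: 13 ethyl (S)-lactate
Product: 14 ethyl (S)-2-[(tert-butyldimethylsilyl)oxy]propanoate
Conditions: TBSCl, imidazole, DMF, rt
Reagents that add atoms: tert-butyldimethylsilyl chloride, CC(C)(C)[Si](C)(C)Cl
Why: Imidazole-promoted O-silylation of the secondary hydroxyl leaves the stereocentre untouched.

Step 7
Reactants: 14 ethyl (S)-2-[(tert-butyldimethylsilyl)oxy]propanoate
Product: 15 (S)-2-[(tert-butyldimethylsilyl)oxy]propanal
Conditions: iBu2AlH (1.1 equiv), CH2Cl2, −78 °C; aqueous Rochelle salt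
Reagents that add atoms: none
Why: Partial ester reduction works because the tetrahedral aluminium hemiacetal is stable at −78 °C and releases the aldehyde only on work-up; the aldehyde is used at once to avoid α-epimerisation.

Step 8
Reactants: 15 (S)-2-[(tert-butyldimethylsilyl)oxy]propanal
Product: 16 (3R,4S)-4-[(tert-butyldimethylsilyl)oxy]-1-(trimethylsilyl)pent-1-yn-3-ol
Conditions: Me3SiC≡CH, n-BuLi, THF, −78 °C; ClTi(OiPr)3; then 15, −78 → −30 °C
Reagents that add atoms: ethynyltrimethylsilane, C#C[Si](C)(C)C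
Why: Felkin–Anh (non-chelation) addition of the bulky, weakly Lewis-acidic titanium acetylide anti to the α-silyloxy group should set C3 as R and give the anti (3R,4S) pattern.

Step 9
Reactants: 16 (3R,4S)-4-[(tert-butyldimethylsilyl)oxy]-1-(trimethylsilyl)pent-1-yn-3-ol
Product: 17 (3R,4S)-pent-1-yne-3,4-diol
Conditions: Bu4NF (2.2 equiv), THF, 0 °C → rt; crude diol carried on after filtration through silica
Reagents that add atoms: none
Why: Fluoride-mediated desilylation cleaves both the O–Si and the C(sp)–Si bond in one operation without touching either stereocentre.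

Step 10
Reactants: 17 (3R,4S)-pent-1-yne-3,4-diol
Product: 18 (4R,5S)-4-ethynyl-2,2,5-trimethyl-1,3-dioxolane
Conditions: Me2C(OMe)2, PPTS (cat.), CH2Cl2, rt
Reagents that add atoms: 2,2-dimethoxypropane, COC(C)(C)OC
Why: Acid-catalysed transacetalisation closes the cis-dioxolane through the O–H bonds only, so the configuration is kept.

Step 11
Reactants: 12 (1S,2S)-1-[4-(benzyloxy)-3-methoxyphenyl]-2-methylbut-3-yn-1-yl (triethylsilyl)ethynyl ether; 18 (4R,5S)-4-ethynyl-2,2,5-trimethyl-1,3-dioxolane
Product: 19 (2S,3S)-2-[4-(benzyloxy)-3-methoxyphenyl]-3-methyl-7-(triethylsilyl)-5-[(4R,5S)-2,2,5-trimethyl-1,3-dioxolan-4-yl]-2,3-dihydro-1-benzofuran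
Conditions: Cp*RuCl(cod) (10 mol %), 18 (3 equiv), ClCH2CH2Cl, 25 °C, 12 added over 4 h; excess 18 recovered
Reagents that add atoms: none
Why: Divalent ruthenium in Cp*RuCl, once freed from cod, couples the two tethered alkynes oxidatively to a bicyclic ruthenacyclopentadiene (C3a–C7a), the side-chain alkyne then inserts, and reductive elimination releases the arene (C4–C5, C6–C7) and the catalyst. The closest known reactions are the Cp*RuCl(cod)-catalysed (2+2+2) cycloadditions of 1,6-diynes bearing one substituted terminus with terminal alkynes, and the rhodium-catalysed cycloadditions of alkynyl-ether- and ynamide-tethered diynes that give fused benzofurans and indolines. The dihydrofuran ring closes in the oxidative coupling as a five-membered ring set up by the three-atom O1–C2–C3 tether, and the benzene ring closes by insertion and reductive elimination as a six-membered carbocycle assembled from three C≡C units. No stereocentre is created, and C2, C3, C1' and C2' are sp3 carbons outside the reacting π-systems, so they should pass through unchanged. The step needs the side chain on C5 and cross- rather than self-cycloaddition: the bulky SiEt3 group on the ynol ether terminus leaves only the C4 end of the metallacycle open to the substituted alkyne carbon (meta outcome), and an excess of 18 with slow addition of 12 should suppress dimerisation. Room temperature keeps the benzylic ynol ether from sigmatropic rearrangement.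

Step 12
Reactants: 19 (2S,3S)-2-[4-(benzyloxy)-3-methoxyphenyl]-3-methyl-7-(triethylsilyl)-5-[(4R,5S)-2,2,5-trimethyl-1,3-dioxolan-4-yl]-2,3-dihydro-1-benzofuran
Product: 20 (2S,3S)-2-[4-(benzyloxy)-3-methoxyphenyl]-7-iodo-3-methyl-5-[(4R,5S)-2,2,5-trimethyl-1,3-dioxolan-4-yl]-2,3-dihydro-1-benzofuran
Conditions: ICl (1.1 equiv), NaHCO3, CH2Cl2, −78 → −40 °C
Reagents that add atoms: iodine monochloride, ClI
Why: Ipso-iododesilylation (electrophilic aromatic substitution) should occur at C7 because it is ortho to O1 and attack there gives a β-silyl-stabilised arenium ion that loses Et3SiCl, a process that at −78 °C should outpace C–H iodination of the pendant ring.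

Step 13
Reactants: 20 (2S,3S)-2-[4-(benzyloxy)-3-methoxyphenyl]-7-iodo-3-methyl-5-[(4R,5S)-2,2,5-trimethyl-1,3-dioxolan-4-yl]-2,3-dihydro-1-benzofuran
Product: 21 (2S,3S)-2-[4-(benzyloxy)-3-methoxyphenyl]-7-methoxy-3-methyl-5-[(4R,5S)-2,2,5-trimethyl-1,3-dioxolan-4-yl]-2,3-dihydro-1-benzofuran
Conditions: NaOMe (5 equiv), CuI (20 mol %), MeOH–DMF, 100 °C
Reagents that add atoms: sodium methoxide, C[O-].[Na+]
Why: Ullmann-type copper-catalysed C–O coupling of an aryl iodide with methoxide is well suited here because the acetonide, the benzyl ether and the cyclic aryl ether are all stable to base.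

Step 14
Reactants: 21 (2S,3S)-2-[4-(benzyloxy)-3-methoxyphenyl]-7-methoxy-3-methyl-5-[(4R,5S)-2,2,5-trimethyl-1,3-dioxolan-4-yl]-2,3-dihydro-1-benzofuran
Product: 22 (1R,2S)-1-{(2S,3S)-2-[4-(benzyloxy)-3-methoxyphenyl]-7-methoxy-3-methyl-2,3-dihydro-1-benzofuran-5-yl}propane-1,2-diol
Conditions: AcOH–H2O–THF (3:1:1), 40 °C
Reagents that add atoms: none
Why: Acid-catalysed hydrolysis of the isopropylidene ketal takes place at the ketal carbon, and acetic acid is too weak to ionise the C1'–O or C2–O1 benzylic bonds, so all four centres should be kept.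

Step 15
Reactants: 22 (1R,2S)-1-{(2S,3S)-2-[4-(benzyloxy)-3-methoxyphenyl]-7-methoxy-3-methyl-2,3-dihydro-1-benzofuran-5-yl}propane-1,2-diol
Product: 23 (1R,2S)-1-[(2S,3S)-2-(4-hydroxy-3-methoxyphenyl)-7-methoxy-3-methyl-2,3-dihydro-1-benzofuran-5-yl]propane-1,2-diol
Conditions: H2 (1 atm), 10% Pd/C, EtOAc, rt, stopped at full conversion
Reagents that add atoms: none
Why: Catalytic hydrogenolysis of an aryl benzyl ether is much faster than cleavage of the C2–O1 ether or of the C1' benzylic alcohol under neutral conditions at one atmosphere.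

**Compound list**

1 | (R)-4-(trimethylsilyl)but-3-yn-2-ol | C[C@@H](O)C#C[Si](C)(C)C | starting material
2 | (R)-4-(trimethylsilyl)but-3-yn-2-yl methanesulfonate | C[C@@H](OS(C)(=O)=O)C#C[Si](C)(C)C | intermediate
3 | 4-(benzyloxy)-3-methoxybenzaldehyde (O-benzylvanillin) | COc1cc(C=O)ccc1OCc1ccccc1 | starting material
4 | ethyl[(aS)-1-(trimethylsilyl)buta-1,2-dien-1-yl]zinc | CC[Zn]C([Si](C)(C)C)=[C@@]=C([H])C | intermediate
5 | (1S,2S)-1-[4-(benzyloxy)-3-methoxyphenyl]-2-methyl-4-(trimethylsilyl)but-3-yn-1-ol | COc1cc([C@@H](O)[C@@H](C)C#C[Si](C)(C)C)ccc1OCc1ccccc1 | intermediate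
6 | trichloroethylene | ClC=C(Cl)Cl | starting material
7 | dichloroethyne | ClC#CCl | intermediate
8 | 1-(benzyloxy)-4-[(1S,2S)-1-{[(E)-1,2-dichloroethenyl]oxy}-2-methyl-4-(trimethylsilyl)but-3-yn-1-yl]-2-methoxybenzene | COc1cc([C@@H](O/C(Cl)=C\Cl)[C@@H](C)C#C[Si](C)(C)C)ccc1OCc1ccccc1 | intermediate
9 | (1S,2S)-1-[4-(benzyloxy)-3-methoxyphenyl]-2-methyl-4-(trimethylsilyl)but-3-yn-1-yl chloroethynyl ether | COc1cc([C@@H](OC#CCl)[C@@H](C)C#C[Si](C)(C)C)ccc1OCc1ccccc1 | intermediate
10 | lithium 2-{(1S,2S)-1-[4-(benzyloxy)-3-methoxyphenyl]-2-methyl-4-(trimethylsilyl)but-3-yn-1-yloxy}ethynide | COc1cc([C@@H](OC#C[Li])[C@@H](C)C#C[Si](C)(C)C)ccc1OCc1ccccc1 | intermediate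
11 | (1S,2S)-1-[4-(benzyloxy)-3-methoxyphenyl]-2-methyl-4-(trimethylsilyl)but-3-yn-1-yl (triethylsilyl)ethynyl ether | COc1cc([C@@H](OC#C[Si](CC)(CC)CC)[C@@H](C)C#C[Si](C)(C)C)ccc1OCc1ccccc1 | intermediate
12 | (1S,2S)-1-[4-(benzyloxy)-3-methoxyphenyl]-2-methylbut-3-yn-1-yl (triethylsilyl)ethynyl ether | COc1cc([C@@H](OC#C[Si](CC)(CC)CC)[C@@H](C)C#C)ccc1OCc1ccccc1 | intermediate
13 | ethyl (S)-lactate | CCOC(=O)[C@H](C)O | starting material
14 | ethyl (S)-2-[(tert-butyldimethylsilyl)oxy]propanoate | CCOC(=O)[C@H](C)O[Si](C)(C)C(C)(C)C | intermediate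
15 | (S)-2-[(tert-butyldimethylsilyl)oxy]propanal | O=C[C@H](C)O[Si](C)(C)C(C)(C)C | intermediate
16 | (3R,4S)-4-[(tert-butyldimethylsilyl)oxy]-1-(trimethylsilyl)pent-1-yn-3-ol | C[Si](C)(C)C#C[C@@H](O)[C@H](C)O[Si](C)(C)C(C)(C)C | intermediate
17 | (3R,4S)-pent-1-yne-3,4-diol | C#C[C@@H](O)[C@H](C)O | intermediate
18 | (4R,5S)-4-ethynyl-2,2,5-trimethyl-1,3-dioxolane | C#C[C@H]1OC(C)(C)O[C@H]1C | intermediate
19 | (2S,3S)-2-[4-(benzyloxy)-3-methoxyphenyl]-3-methyl-7-(triethylsilyl)-5-[(4R,5S)-2,2,5-trimethyl-1,3-dioxolan-4-yl]-2,3-dihydro-1-benzofuran | COc1cc([C@H]2Oc3c([Si](CC)(CC)CC)cc([C@H]4OC(C)(C)O[C@H]4C)cc3[C@@H]2C)ccc1OCc1ccccc1 | intermediate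
20 | (2S,3S)-2-[4-(benzyloxy)-3-methoxyphenyl]-7-iodo-3-methyl-5-[(4R,5S)-2,2,5-trimethyl-1,3-dioxolan-4-yl]-2,3-dihydro-1-benzofuran | COc1cc([C@H]2Oc3c(I)cc([C@H]4OC(C)(C)O[C@H]4C)cc3[C@@H]2C)ccc1OCc1ccccc1 | intermediate
21 | (2S,3S)-2-[4-(benzyloxy)-3-methoxyphenyl]-7-methoxy-3-methyl-5-[(4R,5S)-2,2,5-trimethyl-1,3-dioxolan-4-yl]-2,3-dihydro-1-benzofuran | COc1cc([C@H]2Oc3c(OC)cc([C@H]4OC(C)(C)O[C@H]4C)cc3[C@@H]2C)ccc1OCc1ccccc1 | intermediate
22 | (1R,2S)-1-{(2S,3S)-2-[4-(benzyloxy)-3-methoxyphenyl]-7-methoxy-3-methyl-2,3-dihydro-1-benzofuran-5-yl}propane-1,2-diol | COc1cc([C@H]2Oc3c(OC)cc([C@@H](O)[C@H](C)O)cc3[C@@H]2C)ccc1OCc1ccccc1 | intermediate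
23 | (1R,2S)-1-[(2S,3S)-2-(4-hydroxy-3-methoxyphenyl)-7-methoxy-3-methyl-2,3-dihydro-1-benzofuran-5-yl]propane-1,2-diol (CNP0173101.2) | COc1cc([C@H]2Oc3c(OC)cc([C@@H](O)[C@H](C)O)cc3[C@@H]2C)ccc1O | target

**Step count.** Total: 15 steps. Longest linear sequence: 10 steps (steps 1–5 and 11–15; the lactate branch, steps 6–10 and 11–15, is equally long).

**Steps most likely to fail**

Step 11. The alkyne may insert in the wrong orientation (side chain on C6), or diyne 12 may cyclotrimerise with itself instead of with 18. The fallback makes the cycloaddition fully intramolecular through a disposable silicon tether; it sets out from 12 and 16 and comes back at 19. Selective C-desilylation of 16 (K2CO3, MeOH) gives (3R,4S)-4-[(tert-butyldimethylsilyl)oxy]pent-1-yn-3-ol F1. Diyne 12 is deprotonated at its terminal alkyne (n-BuLi, THF, −78 °C) to the lithium acetylide F2, which with iPr2SiCl2 gives the alkynyl(chloro)diisopropylsilane F3. Adding F1 and imidazole then gives the silyl-ether-linked triyne F4. RhCl(PPh3)3 in toluene at 40 °C should cyclise F4 to the tetracyclic siloxane F5, in which the C4–Si–O–C1' bridge forces the side chain onto C5. Bu4NF in warm DMF should cleave the Si–O bond, protodesilylate C4 and remove the O-silyl group, giving the 7-triethylsilyl diol F6. Acetonide formation (Me2C(OMe)2, PPTS) returns 19.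

Step 12. The pendant dialkoxyphenyl ring may be iodinated in competition with ipso-substitution at the hindered SiEt3 group. The fallback deactivates that ring by a protecting-group switch before halogenation; it sets out from 19 and comes back at 23. Hydrogenolysis of 19 (H2, Pd/C, EtOAc) gives the 7-triethylsilyl phenol F7, and PivCl, Et3N and DMAP give the aryl pivalate F8. ICl at −78 °C should then give the 7-iodo pivalate F9. The methoxylation conditions of step 13 (NaOMe, CuI, MeOH–DMF, 100 °C) should introduce the C7 methoxy group and cleave the pivalate in the same flask, giving the 7-methoxy phenol acetonide F10. Aqueous acetic acid as in step 14 then gives 23 without a final hydrogenolysis.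

Step 2. The anti preference may erode with the electron-rich aromatic aldehyde, so that 5 is obtained mixed with its C1 epimer; C2 is not at risk because it comes from chirality transfer. The fallback sets C1 by reagent-controlled ketone reduction; it sets out from the epimer mixture of 5 and comes back at 5. Oxidation (Dess–Martin periodinane, NaHCO3, CH2Cl2) gives (S)-1-[4-(benzyloxy)-3-methoxyphenyl]-2-methyl-4-(trimethylsilyl)but-3-yn-1-one F11. Corey–Bakshi–Shibata reduction with the (R)-oxazaborolidine and BH3·SMe2 at −40 °C, whose known sense for aryl ketones leads to the (S)-carbinol, should return 5 as the anti isomer.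

**Further compounds**

F1 | step 11 | (3R,4S)-4-[(tert-butyldimethylsilyl)oxy]pent-1-yn-3-ol | C#C[C@@H](O)[C@H](C)O[Si](C)(C)C(C)(C)C
F2 | step 11 | lithium acetylide of diyne 12 | COc1cc([C@@H](OC#C[Si](CC)(CC)CC)[C@@H](C)C#C[Li])ccc1OCc1ccccc1
F3 | step 11 | alkynyl(chloro)diisopropylsilane derived from 12 | COc1cc([C@@H](OC#C[Si](CC)(CC)CC)[C@@H](C)C#C[Si](Cl)(C(C)C)C(C)C)ccc1OCc1ccccc1
F4 | step 11 | silyl-ether-linked triyne | COc1cc([C@@H](OC#C[Si](CC)(CC)CC)[C@@H](C)C#C[Si](C(C)C)(C(C)C)O[C@H](C#C)[C@H](C)O[Si](C)(C)C(C)(C)C)ccc1OCc1ccccc1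
F5 | step 11 | tetracyclic siloxane with a C4–Si(iPr)2–O–C1' bridge | COc1cc([C@H]2Oc3c([Si](CC)(CC)CC)cc4c(c3[C@@H]2C)[Si](C(C)C)(C(C)C)O[C@H]4[C@H](C)O[Si](C)(C)C(C)(C)C)ccc1OCc1ccccc1
F6 | step 11 | (1R,2S)-1-{(2S,3S)-2-[4-(benzyloxy)-3-methoxyphenyl]-3-methyl-7-(triethylsilyl)-2,3-dihydro-1-benzofuran-5-yl}propane-1,2-diol | COc1cc([C@H]2Oc3c([Si](CC)(CC)CC)cc([C@@H](O)[C@H](C)O)cc3[C@@H]2C)ccc1OCc1ccccc1
F7 | step 12 | 2-methoxy-4-{(2S,3S)-3-methyl-7-(triethylsilyl)-5-[(4R,5S)-2,2,5-trimethyl-1,3-dioxolan-4-yl]-2,3-dihydro-1-benzofuran-2-yl}phenol | COc1cc([C@H]2Oc3c([Si](CC)(CC)CC)cc([C@H]4OC(C)(C)O[C@H]4C)cc3[C@@H]2C)ccc1O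
F8 | step 12 | pivalate of F7 | COc1cc([C@H]2Oc3c([Si](CC)(CC)CC)cc([C@H]4OC(C)(C)O[C@H]4C)cc3[C@@H]2C)ccc1OC(=O)C(C)(C)C
F9 | step 12 | 7-iodo pivalate | COc1cc([C@H]2Oc3c(I)cc([C@H]4OC(C)(C)O[C@H]4C)cc3[C@@H]2C)ccc1OC(=O)C(C)(C)C
F10 | step 12 | 2-methoxy-4-{(2S,3S)-7-methoxy-3-methyl-5-[(4R,5S)-2,2,5-trimethyl-1,3-dioxolan-4-yl]-2,3-dihydro-1-benzofuran-2-yl}phenol | COc1cc([C@H]2Oc3c(OC)cc([C@H]4OC(C)(C)O[C@H]4C)cc3[C@@H]2C)ccc1O
F11 | step 2 | (S)-1-[4-(benzyloxy)-3-methoxyphenyl]-2-methyl-4-(trimethylsilyl)but-3-yn-1-one | COc1cc(C(=O)[C@@H](C)C#C[Si](C)(C)C)ccc1OCc1ccccc1
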